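The dihydrofuran ring of the target (O1, C2, C3, C3a, C7a), whose C3 carries a carbon substituent, is read as a contracted pyranone. The C3–C3a bond is made by shifting the arene carbon of a 2-arylchroman-4-one from the carbonyl carbon to the neighbouring CH2. One oxidative operation on a (2R)-flavanone thus closes the five-membered ring, extrudes the carbonyl carbon as a C3 ester and sets C3 trans to the untouched guaiacyl-bearing C2. The precursor is a 5-benzyloxy-7-bromoflavanone with a benzyl-protected guaiacyl group at C2. The bromide later takes the styryl arm, and the ester is exchanged for the resorcinol ring by decarboxylative arylation.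

Key step: step 5

Assumption: the (1R,4R)-diene of step 4 is taken to deliver the aryl group to the Si face of C2 of the chromone, the sense it shows at the β-carbon of cyclic enones; if the opposite sense is found, the (1S,4S)-diene is used and nothing else changes.

Step 1
Reactants: 1 1-(4-bromo-2,6-difluorophenyl)ethan-1-one
Product: 2 1-[2-(benzyloxy)-4-bromo-6-fluorophenyl]ethan-1-one
Conditions: BnOH (1.0 equiv), KOtBu (1.05 equiv), THF, −20 °C to rt
Reagents that add atoms: benzyl alcohol, OCc1ccccc1
Why: Nucleophilic aromatic substitution (SNAr, addition–elimination through a Meisenheimer adduct stabilised by the ortho acetyl group) should replace one fluoride only, because one equivalent of alkoxide is used at low temperature, fluoride is a far better SNAr leaving group than the para bromide, and the first benzyloxy group twists the acetyl group and slows the second substitution.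

Step 2
Reactants: 2 1-[2-(benzyloxy)-4-bromo-6-fluorophenyl]ethan-1-one
Product: 4 1-[2-(benzyloxy)-4-bromo-6-hydroxyphenyl]ethan-1-one, via sulfonylethyl ether 3 (not isolated)
Conditions: MeSO2CH2CH2OH (1.5 equiv), NaH (3 equiv), DMF, 0 °C to rt; aq. HCl work-up
Reagents that add atoms: 2-(methylsulfonyl)ethanol, CS(=O)(=O)CCO
Why: A second SNAr in a dipolar aprotic solvent with the small primary alkoxide, followed in the same flask by base-induced E1cB loss of methyl vinyl sulfone from ether 3, is a known way to turn a carbonyl-activated aryl fluoride into the phenol without hydroxide, and the benzyl ether and the bromide are not affected.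

Step 3
Reactants: 4 1-[2-(benzyloxy)-4-bromo-6-hydroxyphenyl]ethan-1-one
Product: 6 5-(benzyloxy)-7-bromo-4H-chromen-4-one, via enaminone 5 (not isolated)
Conditions: Me2NCH(OMe)2 (2 equiv), toluene, 100 °C; concentrate; conc. HCl, CH2Cl2, 40 °C
Reagents that add atoms: N,N-dimethylformamide dimethyl acetal, COC(OC)N(C)C
Why: Condensation of the methyl ketone with the formamide acetal gives enaminone 5, and acid then triggers conjugate addition of the phenol oxygen and loss of dimethylamine (addition–elimination, 6-endo-trig closure of the pyranone ring), the standard enaminone synthesis of 2,3-unsubstituted chromones.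

Step 4
Reactants: 6 5-(benzyloxy)-7-bromo-4H-chromen-4-one; 7 [4-(benzyloxy)-3-methoxyphenyl]boronic acid
Product: 8 (2R)-5-(benzyloxy)-2-[4-(benzyloxy)-3-methoxyphenyl]-7-bromo-2,3-dihydro-4H-chromen-4-one
Conditions: [RhCl(C2H4)2]2 (2.5 mol %), (1R,4R)-2,5-diphenylbicyclo[2.2.2]octa-2,5-diene (5.5 mol %), 7 (2 equiv), aq. KOH (0.2 equiv), 1,4-dioxane/H2O 10:1, 30 °C
Reagents that add atoms: none
Why: Rhodium-catalysed asymmetric 1,4-addition of an arylboronic acid to a chromone (Hayashi–Miyaura reaction), in which the aryl–rhodium species held by the C2-symmetric diene inserts the C2=C3 bond on the Si face of C2 and so sets the 2R centre by catalyst control before water protonates the oxa-π-allyl intermediate; monovalent rhodium leaves the aryl bromide untouched, and the low base loading and temperature limit retro-oxa-Michael opening of the flavanone.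

Step 5
Reactants: 8 (2R)-5-(benzyloxy)-2-[4-(benzyloxy)-3-methoxyphenyl]-7-bromo-2,3-dihydro-4H-chromen-4-one
Product: 10 methyl (2R,3R)-4-(benzyloxy)-2-[4-(benzyloxy)-3-methoxyphenyl]-6-bromo-2,3-dihydro-1-benzofuran-3-carboxylate (trans), via methyl enol ether 9 (not isolated)
Conditions: PhI(OAc)2 (1.3 equiv), conc. H2SO4 (cat.), HC(OMe)3, rt
Reagents that add atoms: trimethyl orthoformate, COC(OC)OC
Why: Acidic orthoformate converts the C4 ketone into methyl enol ether 9, whose C3 attacks the trivalent iodine reagent on the face opposite the C2 aryl group, and methanol adds to give a C4 dimethyl ketal with an equatorial C3–I(Ph)OAc bond antiperiplanar to the C4–C4a ring bond. Reductive loss of iodobenzene is accompanied by the 1,2-shift of C4a from C4 to C3, and the dimethoxycarbenium ion left behind is demethylated to the methyl ester. The closest known reaction type is the oxidative 1,2-aryl shift of aryl ketone enol ethers with PhI(OAc)2 or Tl(NO3)3 in trimethyl orthoformate, which on flavanones is an established contraction to methyl 2-aryl-2,3-dihydrobenzofuran-3-carboxylates. The dihydrofuran ring is closed by ring contraction and not by cyclisation: the C3–C3a bond forms through an aryl-bridged, formally 3-exo-tet, transition state while the former carbonyl carbon leaves the ring. C3 is set by substrate control, since the iodane enters anti to the C2 aryl group and the migrating carbon displaces it with inversion, which places the ester trans to that aryl group (3R), whereas C2 is not touched and stays R. The step needs ring-A migration to outrun the shift of the C2 aryl group (isoflavone) and dehydrogenation (flavone); the diequatorial aryl/iodane arrangement denies the C2 aryl group antiperiplanar alignment, and the migrating carbon is activated by the ortho benzyloxy group and the ortho ring oxygen and only weakly deactivated by the para bromide.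

Step 6
Reactants: 11 4-(benzyloxy)-3-methoxybenzaldehyde
Product: 12 1-(benzyloxy)-4-ethenyl-2-methoxybenzene
Conditions: Ph3PCH3Br (1.3 equiv), KOtBu (1.25 equiv), THF, 0 °C to rt
Reagents that add atoms: methyltriphenylphosphonium bromide, C[P+](c1ccccc1)(c1ccccc1)c1ccccc1.[Br-]
Why: Wittig methylenation, in which the non-stabilised ylide adds to the aromatic aldehyde and the oxaphosphetane collapses to the terminal alkene and triphenylphosphine oxide, with the benzyl ether untouched.

Step 7
Reactants: 10 methyl (2R,3R)-4-(benzyloxy)-2-[4-(benzyloxy)-3-methoxyphenyl]-6-bromo-2,3-dihydro-1-benzofuran-3-carboxylate; 12 1-(benzyloxy)-4-ethenyl-2-methoxybenzene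
Product: 13 methyl (2R,3R)-4-(benzyloxy)-2-[4-(benzyloxy)-3-methoxyphenyl]-6-[(E)-2-[4-(benzyloxy)-3-methoxyphenyl]ethenyl]-2,3-dihydro-1-benzofuran-3-carboxylate
Conditions: Pd2(dba)3 (2 mol %), P(t-Bu)3·HBF4 (8 mol %), Cy2NMe (1.5 equiv), 12 (1.3 equiv), 1,4-dioxane, rt to 50 °C
Reagents that add atoms: none
Why: Mizoroki–Heck reaction of the unhindered aryl bromide, in which oxidative addition to zerovalent palladium, syn carbopalladation at the terminal alkene carbon and syn β-hydride elimination give the E-stilbene; the bulky phosphine allows a low temperature and the hindered amine is too weak a base to enolise the C3 ester, so both stereocentres are kept.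

Step 8
Reactants: 13 methyl (2R,3R)-4-(benzyloxy)-2-[4-(benzyloxy)-3-methoxyphenyl]-6-[(E)-2-[4-(benzyloxy)-3-methoxyphenyl]ethenyl]-2,3-dihydro-1-benzofuran-3-carboxylate
Product: 14 (2R,3R)-4-(benzyloxy)-2-[4-(benzyloxy)-3-methoxyphenyl]-6-[(E)-2-[4-(benzyloxy)-3-methoxyphenyl]ethenyl]-2,3-dihydro-1-benzofuran-3-carboxylic acid
Conditions: Me3SnOH (6 equiv), ClCH2CH2Cl, 80 °C; 5% aq. HCl wash
Reagents that add atoms: trimethyltin hydroxide, C[Sn](C)(C)O
Why: Methyl ester cleavage with a neutral tin hydroxide, a known hydrolysis for esters with a base-sensitive α-centre, which avoids the ester enolate and with it retro-oxa-Michael opening of the dihydrofuran ring that would erase C2.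

Step 9
Reactants: 14 (2R,3R)-4-(benzyloxy)-2-[4-(benzyloxy)-3-methoxyphenyl]-6-[(E)-2-[4-(benzyloxy)-3-methoxyphenyl]ethenyl]-2,3-dihydro-1-benzofuran-3-carboxylic acid
Product: 15 1,3-dioxo-1,3-dihydro-2H-isoindol-2-yl (2R,3R)-4-(benzyloxy)-2-[4-(benzyloxy)-3-methoxyphenyl]-6-[(E)-2-[4-(benzyloxy)-3-methoxyphenyl]ethenyl]-2,3-dihydro-1-benzofuran-3-carboxylate
Conditions: N-hydroxyphthalimide (1.1 equiv), i-PrN=C=N-i-Pr (1.1 equiv), DMAP (5 mol %), CH2Cl2, 0 °C to rt
Reagents that add atoms: N-hydroxyphthalimide, O=C1c2ccccc2C(=O)N1O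
Why: Carbodiimide-mediated esterification through the O-acylisourea gives the redox-active ester under nearly neutral conditions; C3 is replaced in the next step, and C2, the centre that must be kept, is not involved.

Step 10
Reactants: 15 1,3-dioxo-1,3-dihydro-2H-isoindol-2-yl (2R,3R)-4-(benzyloxy)-2-[4-(benzyloxy)-3-methoxyphenyl]-6-[(E)-2-[4-(benzyloxy)-3-methoxyphenyl]ethenyl]-2,3-dihydro-1-benzofuran-3-carboxylate; 16 1,3-bis(benzyloxy)-5-bromobenzene
Product: 19 (2R,3R)-4-(benzyloxy)-2-[4-(benzyloxy)-3-methoxyphenyl]-6-[(E)-2-[4-(benzyloxy)-3-methoxyphenyl]ethenyl]-3-[3,5-bis(benzyloxy)phenyl]-2,3-dihydro-1-benzofuran, via aryllithium 17 (not isolated), via arylzinc chloride 18 (not isolated)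
Conditions: 16 (3 equiv), n-BuLi (3 equiv), THF, −78 °C; ZnCl2 (3.2 equiv), −78 °C to rt; then 15, NiCl2(dme) (20 mol %), 4,4′-di-tert-butyl-2,2′-bipyridine (40 mol %), THF/DMF, rt
Reagents that add atoms: none
Why: Nickel-catalysed decarboxylative Negishi-type arylation of a redox-active ester, in which electron transfer from low-valent nickel releases CO2 and the planar benzylic C3 radical, the aryl–nickel species captures it and reductive elimination forms the C3–aryl bond on the face anti to the C2 aryl group (substrate control, 3R, trans); opening of the radical by C2–O1 scission is disfavoured because that bond lies near the nodal plane of the benzylic radical, and the stilbene and the benzyl ethers are inert to the arylzinc reagent.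

Step 11
Reactants: 19 (2R,3R)-4-(benzyloxy)-2-[4-(benzyloxy)-3-methoxyphenyl]-6-[(E)-2-[4-(benzyloxy)-3-methoxyphenyl]ethenyl]-3-[3,5-bis(benzyloxy)phenyl]-2,3-dihydro-1-benzofuran
Product: 20 5-[(2R,3R)-4-hydroxy-2-(4-hydroxy-3-methoxyphenyl)-6-[(E)-2-(4-hydroxy-3-methoxyphenyl)ethenyl]-2,3-dihydro-1-benzofuran-3-yl]benzene-1,3-diol
Conditions: BCl3 (1 M in CH2Cl2, 12 equiv), C6HMe5 (15 equiv), CH2Cl2, −78 °C; MeOH quench at −78 °C
Reagents that add atoms: none
Why: Lewis-acid cleavage of the five aryl benzyl ethers with pentamethylbenzene as a non-basic benzyl-cation scavenger, a known global debenzylation for benzyl-protected oligostilbenes; at −78 °C the two aryl methyl ethers, the E-alkene and the benzylic C2–O1 bond are expected to survive and the scavenger prevents C-benzylation of the electron-rich rings, so both stereocentres reach the target unchanged.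

Compound list
1 | 1-(4-bromo-2,6-difluorophenyl)ethan-1-one | CC(=O)c1c(F)cc(Br)cc1F | starting material
2 | 1-[2-(benzyloxy)-4-bromo-6-fluorophenyl]ethan-1-one | CC(=O)c1c(F)cc(Br)cc1OCc1ccccc1 | intermediate
3 | 1-{2-(benzyloxy)-4-bromo-6-[2-(methanesulfonyl)ethoxy]phenyl}ethan-1-one (formed in the flask) | CC(=O)c1c(OCCS(C)(=O)=O)cc(Br)cc1OCc1ccccc1 | intermediate
4 | 1-[2-(benzyloxy)-4-bromo-6-hydroxyphenyl]ethan-1-one | CC(=O)c1c(O)cc(Br)cc1OCc1ccccc1 | intermediate
5 | (2E)-1-[2-(benzyloxy)-4-bromo-6-hydroxyphenyl]-3-(dimethylamino)prop-2-en-1-one (formed in the flask) | CN(C)/C=C/C(=O)c1c(O)cc(Br)cc1OCc1ccccc1 | intermediate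
6 | 5-(benzyloxy)-7-bromo-4H-chromen-4-one | O=c1ccoc2cc(Br)cc(OCc3ccccc3)c12 | intermediate
7 | [4-(benzyloxy)-3-methoxyphenyl]boronic acid | COc1cc(B(O)O)ccc1OCc1ccccc1 | starting material
8 | (2R)-5-(benzyloxy)-2-[4-(benzyloxy)-3-methoxyphenyl]-7-bromo-2,3-dihydro-4H-chromen-4-one | Brc1cc(OCc3ccccc3)c2c(c1)O[C@@H](c1ccc(OCc3ccccc3)c(OC)c1)CC2=O | intermediate
9 | (2R)-5-(benzyloxy)-2-[4-(benzyloxy)-3-methoxyphenyl]-7-bromo-4-methoxy-2H-chromene (formed in the flask) | Brc1cc(OCc3ccccc3)c2c(c1)O[C@@H](c1ccc(OCc3ccccc3)c(OC)c1)C=C2OC | intermediate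
10 | methyl (2R,3R)-4-(benzyloxy)-2-[4-(benzyloxy)-3-methoxyphenyl]-6-bromo-2,3-dihydro-1-benzofuran-3-carboxylate (trans) | Brc1cc(OCc3ccccc3)c2c(c1)O[C@@H](c1ccc(OCc3ccccc3)c(OC)c1)[C@@H]2C(=O)OC | intermediate
11 | 4-(benzyloxy)-3-methoxybenzaldehyde | COc1cc(C=O)ccc1OCc1ccccc1 | starting material
12 | 1-(benzyloxy)-4-ethenyl-2-methoxybenzene | COc1cc(C=C)ccc1OCc1ccccc1 | intermediate
13 | methyl (2R,3R)-4-(benzyloxy)-2-[4-(benzyloxy)-3-methoxyphenyl]-6-[(E)-2-[4-(benzyloxy)-3-methoxyphenyl]ethenyl]-2,3-dihydro-1-benzofuran-3-carboxylate | COc1cc(/C=C/c2cc(OCc3ccccc3)c3c(c2)O[C@@H](c2ccc(OCc4ccccc4)c(OC)c2)[C@@H]3C(=O)OC)ccc1OCc1ccccc1 | intermediate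
14 | (2R,3R)-4-(benzyloxy)-2-[4-(benzyloxy)-3-methoxyphenyl]-6-[(E)-2-[4-(benzyloxy)-3-methoxyphenyl]ethenyl]-2,3-dihydro-1-benzofuran-3-carboxylic acid | COc1cc(/C=C/c2cc(OCc3ccccc3)c3c(c2)O[C@@H](c2ccc(OCc4ccccc4)c(OC)c2)[C@@H]3C(=O)O)ccc1OCc1ccccc1 | intermediate
15 | 1,3-dioxo-1,3-dihydro-2H-isoindol-2-yl (2R,3R)-4-(benzyloxy)-2-[4-(benzyloxy)-3-methoxyphenyl]-6-[(E)-2-[4-(benzyloxy)-3-methoxyphenyl]ethenyl]-2,3-dihydro-1-benzofuran-3-carboxylate | COc1cc(/C=C/c2cc(OCc3ccccc3)c3c(c2)O[C@@H](c2ccc(OCc4ccccc4)c(OC)c2)[C@@H]3C(=O)ON2C(=O)c3ccccc3C2=O)ccc1OCc1ccccc1 | intermediate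
16 | 1,3-bis(benzyloxy)-5-bromobenzene | Brc1cc(OCc2ccccc2)cc(OCc2ccccc2)c1 | starting material
17 | [3,5-bis(benzyloxy)phenyl]lithium (formed in the flask) | [Li]c1cc(OCc2ccccc2)cc(OCc2ccccc2)c1 | intermediate
18 | [3,5-bis(benzyloxy)phenyl]zinc chloride (formed in the flask) | Cl[Zn]c1cc(OCc2ccccc2)cc(OCc2ccccc2)c1 | intermediate
19 | (2R,3R)-4-(benzyloxy)-2-[4-(benzyloxy)-3-methoxyphenyl]-6-[(E)-2-[4-(benzyloxy)-3-methoxyphenyl]ethenyl]-3-[3,5-bis(benzyloxy)phenyl]-2,3-dihydro-1-benzofuran | COc1cc(/C=C/c2cc(OCc3ccccc3)c3c(c2)O[C@@H](c2ccc(OCc4ccccc4)c(OC)c2)[C@@H]3c2cc(OCc3ccccc3)cc(OCc3ccccc3)c2)ccc1OCc1ccccc1 | intermediate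
20 | 5-[(2R,3R)-4-hydroxy-2-(4-hydroxy-3-methoxyphenyl)-6-[(E)-2-(4-hydroxy-3-methoxyphenyl)ethenyl]-2,3-dihydro-1-benzofuran-3-yl]benzene-1,3-diol | COc1cc(/C=C/c2cc(O)c3c(c2)O[C@@H](c2ccc(O)c(OC)c2)[C@@H]3c2cc(O)cc(O)c2)ccc1O | target

Total step count: 11. Longest linear sequence: 10 steps (steps 1–5 and 7–11, from 1 to 20); step 6 is a one-step side branch.

Steps most likely to fail

Step 5 (ring contraction). The enol ether may form slowly next to the peri benzyloxy group. After iodination the C2 aryl group may shift in place of C4a, or elimination may give the flavone. Acid may also ionise the benzylic C2–O1 bond and erode the enantiomeric purity. The fallback sets out from 8 and returns at 10, and forms the same C3–C3a bond by a Wolff ring contraction. Deprotonation of 8 with LiN(SiMe3)2 in THF at −78 °C and C-acylation with CF3CO2CH2CF3 should give the 3-trifluoroacetyl ketone F1. Deacylative diazo transfer (MsN3, Et3N, MeCN, rt) should give the 3-diazo ketone F2. Irradiation (350 nm, MeOH, 0 °C) should bring about the Wolff rearrangement with trapping by methanol, expected to give 10 together with its cis epimer F3. NaOMe in MeOH should equilibrate F3 to the trans ester 10. C2 is not involved at any stage.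

Step 10 (decarboxylative arylation). The C3 radical may be captured on both faces, or be lost by dimerisation or hydrogen abstraction. The C3–nickel species may lose a β-hydride towards the aromatic benzofuran, and the arylzinc reagent may attack the activated ester. The fallback sets out from 15 and returns at 19, and is a reductive cross-electrophile coupling that needs no preformed organozinc reagent. Quenching aryllithium 17 with I2 at −78 °C should give 1,3-bis(benzyloxy)-5-iodobenzene F4. Coupling of 15 with F4 under NiBr2(dme), 4,4′-di-tert-butyl-2,2′-bipyridine and Zn dust in DMA at rt generates the aryl–nickel partner by oxidative addition and keeps the radical concentration low. It should give 19 with the same anti delivery.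

Step 4 (asymmetric conjugate addition). The chromone is deactivated by the peri benzyloxy group, so insertion may be slow and protodeboronation of 7 may outpace it. Facial discrimination may be incomplete, and base may open the flavanone to the chalcone and racemise it. The fallback sets out from 4 and returns at 8. Claisen–Schmidt condensation of 4 with aldehyde 11 (KOH, EtOH, rt) should give the 2′-hydroxychalcone F5. Oxa-Michael cyclisation (NaOAc, EtOH, reflux) should give the racemic flavanone F6. Preparative chromatography on a chiral stationary phase should deliver 8 and the (2S)-flavanone F7, which base returns to F6 through F5 for recycling.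

Further compounds
F1 | step 5 | 3-(trifluoroacetyl) derivative of 8, drawn as the enol 5-(benzyloxy)-2-[4-(benzyloxy)-3-methoxyphenyl]-7-bromo-3-(trifluoroacetyl)-2H-chromen-4-ol (C2 as in 8) | Brc1cc(OCc3ccccc3)c2c(c1)O[C@@H](c1ccc(OCc3ccccc3)c(OC)c1)C(C(=O)C(F)(F)F)=C2O
F2 | step 5 | 5-(benzyloxy)-2-[4-(benzyloxy)-3-methoxyphenyl]-7-bromo-3-diazo-2,3-dihydro-4H-chromen-4-one (C2 as in 8; the descriptor becomes 2S by priority only) | Brc1cc(OCc3ccccc3)c2c(c1)O[C@@H](c1ccc(OCc3ccccc3)c(OC)c1)C(=[N+]=[N-])C2=O
F3 | step 5 | methyl (2R,3S)-4-(benzyloxy)-2-[4-(benzyloxy)-3-methoxyphenyl]-6-bromo-2,3-dihydro-1-benzofuran-3-carboxylate (cis) | Brc1cc(OCc3ccccc3)c2c(c1)O[C@@H](c1ccc(OCc3ccccc3)c(OC)c1)[C@H]2C(=O)OC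
F4 | step 10 | 1,3-bis(benzyloxy)-5-iodobenzene | Ic1cc(OCc2ccccc2)cc(OCc2ccccc2)c1
F5 | step 4 | (2E)-1-[2-(benzyloxy)-4-bromo-6-hydroxyphenyl]-3-[4-(benzyloxy)-3-methoxyphenyl]prop-2-en-1-one | COc1cc(/C=C/C(=O)c2c(O)cc(Br)cc2OCc2ccccc2)ccc1OCc1ccccc1
F6 | step 4 | racemic 5-(benzyloxy)-2-[4-(benzyloxy)-3-methoxyphenyl]-7-bromo-2,3-dihydro-4H-chromen-4-one | Brc1cc(OCc3ccccc3)c2c(c1)OC(c1ccc(OCc3ccccc3)c(OC)c1)CC2=O
F7 | step 4 | (2S)-5-(benzyloxy)-2-[4-(benzyloxy)-3-methoxyphenyl]-7-bromo-2,3-dihydro-4H-chromen-4-one | Brc1cc(OCc3ccccc3)c2c(c1)O[C@H](c1ccc(OCc3ccccc3)c(OC)c1)CC2=O
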